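**Plan**

Locants: chromene O1–C8a. C1′ is the cyclopentane carbon carrying the CH2C(=O) arm and C2′ the one carrying the enone arm.
Cuts: Z-CH=CH goes back to C≡C and both ketones to carbinols. Then come the CH(OH)–CH2 bond next to C1′ (chromenylacetaldehyde + neopentyl-type alkyllithium), the C2′CH(O)–C≡C bond (aldehyde + acetylide) and C3=C4 (chroman dehydrogenation). Last, C4–C4a and O1–C8a are cut together (aryl iodide + gamma-bromo tertiary alcohol).
Enabling feature: in the benzene ring C8a (bearing O1) and C4a (bearing C4) are neighbours, and C8, the other neighbour of C8a, carries the methyl group. An iodide on C8a therefore has exactly one free ortho C–H, at C4a, so a C3 bromo alcohol can only be attached as the dihydropyran ring.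
Forward: the dihydropyran ring is closed on the arene (step 6). The cyclopentane is taken from a cis-1,5-dimethylbicyclo[3.3.0]octanone whose second ring is cleaved (step 13). The two fragments are joined in step 17 and four finishing steps follow.
Stereochemistry: C2 comes from a Katsuki–Sharpless epoxidation and a hydride opening that leaves the tertiary C–O bond intact. The cis C1′/C2′ methyls are built into the bicyclic diketone, and their absolute sense comes from enantioselective deprotonation of a meso ketone. The Z-alkene comes from syn hydrogenation.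

Key step: step 6

Assumption: lithium (R,R)-bis(1-phenylethyl)amide is taken to remove the enantiotopic proton that leads to the (1R,5S)-enol ether of step 12. If the sense proves opposite, the equally available (S,S)-amide is used in the same way.
Remark: the carbinol carbons created in steps 15 and 17 are carried as epimer mixtures (drawn without descriptor), because both become carbonyl carbons in step 19. All 2H-chromenes are handled with exclusion of UV light.

**Fragment 1**

Step 1
Reactants: 1 but-3-yn-1-ol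
Product: 2 tert-butyl(but-3-yn-1-yloxy)diphenylsilane
Conditions: t-BuPh2SiCl, imidazole, CH2Cl2, rt
Reagents that add atoms: tert-butyl(chloro)diphenylsilane, CC(C)(C)[Si](Cl)(c1ccccc1)c1ccccc1
Why: Standard silylation of a primary alcohol; the bulky, migration-resistant silyl group is chosen because a silyl shift between the two primary oxygens of diol 7 would erode its enantiopurity.

Step 2
Reactants: 2 tert-butyl(but-3-yn-1-yloxy)diphenylsilane
Product: 5 (E)-5-(tert-butyldiphenylsilyloxy)-3-methylpent-2-en-1-ol, via alkenylalane 3 (not isolated), via lithium alanate 4 (not isolated)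
Conditions: Me3Al (2.5 equiv), Cp2ZrCl2 (0.25 equiv), CH2Cl2, 0 °C to rt; n-BuLi, hexane/THF, −30 °C; (CH2O)n, rt; aqueous work-up
Reagents that add atoms: trimethylaluminium, C[Al](C)C; formaldehyde (as paraformaldehyde), C=O
Why: Negishi zirconium-catalysed carboalumination adds CH3 and Al syn with Al at the terminus, and the derived alanate transfers the alkenyl group to formaldehyde with retention, which fixes the E geometry.

Step 3
Reactants: 5 (E)-5-(tert-butyldiphenylsilyloxy)-3-methylpent-2-en-1-ol
Product: 6 [(2R,3R)-3-[2-(tert-butyldiphenylsilyloxy)ethyl]-3-methyloxiran-2-yl]methanol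
Conditions: Ti(OiPr)4 (10 mol %), D-(−)-diethyl tartrate (12 mol %), t-BuOOH, 4 Å molecular sieves, CH2Cl2, −20 °C
Reagents that add atoms: tert-butyl hydroperoxide, CC(C)(C)OO
Why: Katsuki–Sharpless asymmetric epoxidation of an E-trisubstituted allylic alcohol of the geraniol type, in which the D-(−)-tartrate directs oxygen to the face that gives the (2R,3R)-epoxide and so sets the future C2.

Step 4
Reactants: 6 [(2R,3R)-3-[2-(tert-butyldiphenylsilyloxy)ethyl]-3-methyloxiran-2-yl]methanol
Product: 7 (3S)-5-(tert-butyldiphenylsilyloxy)-3-methylpentane-1,3-diol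
Conditions: NaAlH2(OCH2CH2OCH3)2, THF, 0 °C to rt
Reagents that add atoms: none
Why: Hydroxyl-directed hydride opening of a 2,3-epoxy alcohol delivers hydride to C2 (1,3-diol selectivity) and breaks only the C2–O bond, so the tertiary carbinol centre keeps its configuration.

Step 5
Reactants: 7 (3S)-5-(tert-butyldiphenylsilyloxy)-3-methylpentane-1,3-diol
Product: 8 (3R)-1-bromo-5-(tert-butyldiphenylsilyloxy)-3-methylpentan-3-ol
Conditions: CBr4, PPh3, CH2Cl2, 0 °C
Reagents that add atoms: carbon tetrabromide, BrC(Br)(Br)Br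
Why: The Appel bromination is an SN2 displacement of an alkoxyphosphonium salt and therefore takes the primary hydroxyl and leaves the tertiary one (the descriptor changes only because Br outranks O).

Step 6
Reactants: 8 (3R)-1-bromo-5-(tert-butyldiphenylsilyloxy)-3-methylpentan-3-ol; 9 4-iodo-3-methylanisole
Product: 10 (2S)-2-[2-(tert-butyldiphenylsilyloxy)ethyl]-6-methoxy-2,8-dimethylchroman
Conditions: Pd(OAc)2 (10 mol %), XPhos (2-dicyclohexylphosphino-2′,4′,6′-triisopropylbiphenyl, 20 mol %), norbornene (2 equiv), Cs2CO3 (3 equiv), MeCN, 85 °C, argon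
Reagents that add atoms: none
Why: Proposed new method: zerovalent palladium inserts into the C8a–I bond of 9, norbornene carbopalladation and C–H palladation at the only free ortho position (C4a) give the five-membered aryl–norbornyl palladacycle, the primary C–Br bond of 8 adds oxidatively to this divalent palladium, and reductive elimination from tetravalent palladium forms C4–C4a. With both ortho positions now occupied, norbornene is expelled by beta-carbon elimination and the aryl divalent palladium at C8a is captured by the tethered tertiary alkoxide. The dihydropyran ring then closes by C(sp2)–O reductive elimination from a seven-membered oxapalladacycle (Pd, C8a, C4a, C4, C3, C2, O), a step the bulky biarylphosphine is chosen to accelerate. The closest known reactions are the Catellani ortho-alkylation of ortho-substituted aryl iodides with primary alkyl bromides, its epoxide variant that ends in C–O closure to dihydrobenzofurans, and the palladium-catalysed cyclisation of 4-(2-haloaryl)-2-methylbutan-2-ols to 2,2-dialkylchromans. No stereocentre is created and none of the four bonds at C2 is touched, so the epoxidation-derived configuration is carried through, and the tertiary alkoxide has no carbinol hydrogen for beta-hydride elimination. The required regiochemistry (carbon at C4a, oxygen at C8a) is fixed by the position of iodine and the blocking C8 methyl, while the weak carbonate base keeps the alkoxide concentration low and so holds back oxetane formation from 8.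

Step 7
Reactants: 10 (2S)-2-[2-(tert-butyldiphenylsilyloxy)ethyl]-6-methoxy-2,8-dimethylchroman
Product: 11 (2R)-2-[2-(tert-butyldiphenylsilyloxy)ethyl]-6-methoxy-2,8-dimethyl-2H-chromene
Conditions: DDQ (1.5 equiv), toluene, 80 °C, dark
Reagents that add atoms: none
Why: DDQ dehydrogenation of an electron-rich chroman abstracts hydride from benzylic C4 (cation stabilised by O1 through C8a) and loss of a C3 proton installs C3=C4 without touching quaternary C2 (the descriptor changes by priority only).

Step 8
Reactants: 11 (2R)-2-[2-(tert-butyldiphenylsilyloxy)ethyl]-6-methoxy-2,8-dimethyl-2H-chromene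
Product: 12 2-[(2R)-6-methoxy-2,8-dimethyl-2H-chromen-2-yl]ethanol
Conditions: Bu4NF, THF, rt
Reagents that add atoms: none
Why: Fluoride-induced desilylation is driven by the Si–F bond, and nothing else in 11 is sensitive to fluoride or mild base.

Step 9
Reactants: 12 2-[(2R)-6-methoxy-2,8-dimethyl-2H-chromen-2-yl]ethanol
Product: 13 [(2R)-6-methoxy-2,8-dimethyl-2H-chromen-2-yl]acetaldehyde
Conditions: Dess–Martin periodinane, CH2Cl2, 0 °C to rt
Reagents that add atoms: none
Why: The Dess–Martin oxidation stops at the aldehyde in a near-neutral medium, which avoids enolisation and beta-elimination of the aryloxide.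

**Fragment 2**

Step 10
Reactants: 14 cis-1,5-dimethylbicyclo[3.3.0]octane-3,7-dione
Product: 15 cis-1,5-dimethylbicyclo[3.3.0]octane-3,7-dione mono(2,2-dimethylpropane-1,3-diyl) ketal
Conditions: 2,2-dimethylpropane-1,3-diol (1 equiv), p-TsOH (cat.), toluene, reflux, Dean–Stark
Reagents that add atoms: 2,2-dimethylpropane-1,3-diol, OCC(C)(C)CO
Why: Acid-catalysed ketalisation with one equivalent of diol differentiates the two equivalent ketones statistically (diketone and bisketal are recycled), and the cis vicinal quaternary methyls that become C1′/C2′ are already present in 14.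

Step 11
Reactants: 15 cis-1,5-dimethylbicyclo[3.3.0]octane-3,7-dione mono(2,2-dimethylpropane-1,3-diyl) ketal
Product: 18 cis-1,5-dimethylbicyclo[3.3.0]octan-3-one (meso), via hydrazone 16 (not isolated), via deoxygenated ketal 17 (not isolated)
Conditions: N2H4·H2O, KOH, diethylene glycol, 130 then 195 °C; crude ketal: 2 M HCl, THF, rt
Reagents that add atoms: water, O
Why: The Wolff–Kishner reduction (Huang-Minlon procedure) removes the free carbonyl under basic conditions that a ketal tolerates, and acid hydrolysis then unmasks the remaining ketone.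

Step 12
Reactants: 18 cis-1,5-dimethylbicyclo[3.3.0]octan-3-one (meso)
Product: 20 (1R,5S)-1,5-dimethyl-3-(trimethylsilyloxy)bicyclo[3.3.0]oct-2-ene, via lithium enolate 19 (not isolated)
Conditions: (R,R)-bis(1-phenylethyl)amine hydrochloride, n-BuLi (2 equiv), THF, −78 °C to rt; 18, −78 °C; Me3SiCl, −78 °C
Reagents that add atoms: chlorotrimethylsilane, C[Si](C)(C)Cl
Why: Chiral lithium amide desymmetrisation in the presence of LiCl, known for meso bicyclo[3.3.0]octan-3-ones including the 7-ketal of this dimethyl ring system, distinguishes the enantiotopic C2/C4 methylenes, and O-silylation freezes the result, which fixes the absolute configuration of C1′ and C2′.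

Step 13
Reactants: 20 (1R,5S)-1,5-dimethyl-3-(trimethylsilyloxy)bicyclo[3.3.0]oct-2-ene
Product: 21 2-[(1S,2S)-2-formyl-1,2-dimethylcyclopentyl]acetic acid
Conditions: O3, CH2Cl2/MeOH, −78 °C; Me2S, −78 °C to rt
Reagents that add atoms: ozone, [O-][O+]=O
Why: Ozonolysis of a silyl enol ether with reductive work-up cleaves C2=C3 to an aldehyde on one quaternary carbon (C2′) and a carboxylic acid one CH2 away from the other (C1′), without touching either stereocentre.

Step 14
Reactants: 22 2-methylbut-3-yn-2-ol
Product: 23 tert-butyl(dimethyl)[(2-methylbut-3-yn-2-yl)oxy]silane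
Conditions: t-BuMe2SiOTf, 2,6-lutidine, CH2Cl2, 0 °C
Reagents that add atoms: tert-butyldimethylsilyl triflate, CC(C)(C)[Si](C)(C)OS(=O)(=O)C(F)(F)F
Why: Silyl triflate with lutidine is the standard silylation of a hindered tertiary propargylic alcohol.

Step 15
Reactants: 21 2-[(1S,2S)-2-formyl-1,2-dimethylcyclopentyl]acetic acid; 23 tert-butyl(dimethyl)[(2-methylbut-3-yn-2-yl)oxy]silane
Product: 27 2-[(1S,2S)-2-[1,4-bis(tert-butyldimethylsilyloxy)-4-methylpent-2-yn-1-yl]-1,2-dimethylcyclopentyl]acetic acid (both carbinol epimers), via lithium acetylide 24 (not isolated), via dilithium alkoxide carboxylate 25 (not isolated), via silyl ester 26 (not isolated)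
Conditions: 23, n-BuLi, THF, −78 °C; 21 (0.45 equiv), −78 to −20 °C; t-BuMe2SiOTf, −78 to 0 °C; K2CO3 (cat.), MeOH/H2O, rt, then pH 4
Reagents that add atoms: tert-butyldimethylsilyl triflate, CC(C)(C)[Si](C)(C)OS(=O)(=O)C(F)(F)F
Why: 1,2-Addition of a lithium acetylide to a non-enolisable neopentyl aldehyde (the first equivalent only deprotonates the acid) is followed by in situ O-silylation so that the delta-hydroxy acid cannot lactonise; the new carbinol centre is uncontrolled and is erased in step 19.

Step 16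
Reactants: 27 2-[(1S,2S)-2-[1,4-bis(tert-butyldimethylsilyloxy)-4-methylpent-2-yn-1-yl]-1,2-dimethylcyclopentyl]acetic acid (both carbinol epimers)
Product: 29 (1S,2R)-1-[1,4-bis(tert-butyldimethylsilyloxy)-4-methylpent-2-yn-1-yl]-2-(iodomethyl)-1,2-dimethylcyclopentane, via thiohydroxamate ester 28 (not isolated)
Conditions: 1-hydroxypyridine-2(1H)-thione, DCC, DMAP (cat.), CH2Cl2, 0 °C, dark; CHI3, tungsten lamp, rt
Reagents that add atoms: iodoform, IC(I)I
Why: In the Barton decarboxylative iodination the thiohydroxamate ester fragments under visible light, CO2 is lost and the primary radical should abstract iodine from CHI3 faster than it can cyclise onto the alkyne, which gives the neopentyl iodide without any SN2 step at that hindered carbon.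

**Union and finishing steps**

Step 17
Reactants: 29 (1S,2R)-1-[1,4-bis(tert-butyldimethylsilyloxy)-4-methylpent-2-yn-1-yl]-2-(iodomethyl)-1,2-dimethylcyclopentane; 13 [(2R)-6-methoxy-2,8-dimethyl-2H-chromen-2-yl]acetaldehyde
Product: 31 1-[(1S,2S)-2-{2-hydroxy-3-[(2R)-6-methoxy-2,8-dimethyl-2H-chromen-2-yl]propyl}-1,2-dimethylcyclopentyl]-1,4-bis(tert-butyldimethylsilyloxy)-4-methylpent-2-yne (carbinol epimers), via alkyllithium 30 (not isolated)
Conditions: 29, t-BuLi (2.1 equiv), Et2O/pentane, −78 °C; 13, −78 °C; H2O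
Reagents that add atoms: none
Why: Lithium–iodine exchange with two equivalents of t-BuLi is fast at −78 °C, the primary alkyllithium has no beta-hydrogen and is too cold to carbolithiate the alkyne, and it adds 1,2 to the aldehyde; the new carbinol centre is uncontrolled and is erased in step 19.

Step 18
Reactants: 31 1-[(1S,2S)-2-{2-hydroxy-3-[(2R)-6-methoxy-2,8-dimethyl-2H-chromen-2-yl]propyl}-1,2-dimethylcyclopentyl]-1,4-bis(tert-butyldimethylsilyloxy)-4-methylpent-2-yne (carbinol epimers)
Product: 32 1-[(1S,2S)-2-{2-hydroxy-3-[(2R)-6-methoxy-2,8-dimethyl-2H-chromen-2-yl]propyl}-1,2-dimethylcyclopentyl]-4-methylpent-2-yne-1,4-diol (carbinol epimers)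
Conditions: Bu4NF, THF, rt to 45 °C
Reagents that add atoms: none
Why: Fluoride desilylation removes both silyl ethers while the molecule still contains no base-sensitive carbonyl group.

Step 19
Reactants: 32 1-[(1S,2S)-2-{2-hydroxy-3-[(2R)-6-methoxy-2,8-dimethyl-2H-chromen-2-yl]propyl}-1,2-dimethylcyclopentyl]-4-methylpent-2-yne-1,4-diol (carbinol epimers)
Product: 33 4-hydroxy-1-[(1S,2S)-2-{3-[(2R)-6-methoxy-2,8-dimethyl-2H-chromen-2-yl]-2-oxopropyl}-1,2-dimethylcyclopentyl]-4-methylpent-2-yn-1-one
Conditions: Dess–Martin periodinane (3 equiv), CH2Cl2, 0 °C to rt, dark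
Reagents that add atoms: none
Why: The Dess–Martin oxidation converts both secondary carbinols, cannot touch the tertiary one, and its near-neutral medium spares the beta-aryloxy ketone from retro-oxa-Michael opening that would scramble C2; all epimers converge here, and material from the minor antipode of fragment 2 is a diastereomer that should be removable by chromatography.

Step 20
Reactants: 33 4-hydroxy-1-[(1S,2S)-2-{3-[(2R)-6-methoxy-2,8-dimethyl-2H-chromen-2-yl]-2-oxopropyl}-1,2-dimethylcyclopentyl]-4-methylpent-2-yn-1-one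
Product: 34 (Z)-4-hydroxy-1-[(1S,2S)-2-{3-[(2R)-6-methoxy-2,8-dimethyl-2H-chromen-2-yl]-2-oxopropyl}-1,2-dimethylcyclopentyl]-4-methylpent-2-en-1-one (CNP0137762.2)
Conditions: H2 (1 atm), Pd/CaCO3 poisoned with Pb(OAc)2, quinoline, EtOAc, rt, stopped after one equivalent of H2
Reagents that add atoms: none
Why: Lindlar-type semihydrogenation adds H2 syn to the alkyne and so gives the Z-enone, while the poisoned catalyst should leave the C3=C4 bond and the ketones alone.

**Compound list**

1 | but-3-yn-1-ol | C#CCCO | starting material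
2 | tert-butyl(but-3-yn-1-yloxy)diphenylsilane | C#CCCO[Si](c1ccccc1)(c1ccccc1)C(C)(C)C | intermediate
3 | [(E)-4-(tert-butyldiphenylsilyloxy)-2-methylbut-1-en-1-yl]dimethylalane | C[Al](C)/C=C(\C)CCO[Si](c1ccccc1)(c1ccccc1)C(C)(C)C | intermediate
4 | lithium butyl[(E)-4-(tert-butyldiphenylsilyloxy)-2-methylbut-1-en-1-yl]dimethylalanate | [Li+].CCCC[Al-](C)(C)/C=C(\C)CCO[Si](c1ccccc1)(c1ccccc1)C(C)(C)C | intermediate
5 | (E)-5-(tert-butyldiphenylsilyloxy)-3-methylpent-2-en-1-ol | OC/C=C(\C)CCO[Si](c1ccccc1)(c1ccccc1)C(C)(C)C | intermediate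
6 | [(2R,3R)-3-[2-(tert-butyldiphenylsilyloxy)ethyl]-3-methyloxiran-2-yl]methanol | OC[C@H]1O[C@]1(C)CCO[Si](c2ccccc2)(c2ccccc2)C(C)(C)C | intermediate
7 | (3S)-5-(tert-butyldiphenylsilyloxy)-3-methylpentane-1,3-diol | OCC[C@@](C)(CCO[Si](c1ccccc1)(c1ccccc1)C(C)(C)C)O | intermediate
8 | (3R)-1-bromo-5-(tert-butyldiphenylsilyloxy)-3-methylpentan-3-ol | BrCC[C@@](C)(CCO[Si](c1ccccc1)(c1ccccc1)C(C)(C)C)O | intermediate
9 | 4-iodo-3-methylanisole | COc1ccc(I)c(C)c1 | starting material
10 | (2S)-2-[2-(tert-butyldiphenylsilyloxy)ethyl]-6-methoxy-2,8-dimethylchroman | COc1cc(C)c2c(c1)CC[C@@](C)(CCO[Si](c3ccccc3)(c3ccccc3)C(C)(C)C)O2 | intermediate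
11 | (2R)-2-[2-(tert-butyldiphenylsilyloxy)ethyl]-6-methoxy-2,8-dimethyl-2H-chromene | COc1cc(C)c2c(c1)C=C[C@@](C)(CCO[Si](c3ccccc3)(c3ccccc3)C(C)(C)C)O2 | intermediate
12 | 2-[(2R)-6-methoxy-2,8-dimethyl-2H-chromen-2-yl]ethanol | COc1cc(C)c2c(c1)C=C[C@@](C)(CCO)O2 | intermediate
13 | [(2R)-6-methoxy-2,8-dimethyl-2H-chromen-2-yl]acetaldehyde | COc1cc(C)c2c(c1)C=C[C@@](C)(CC=O)O2 | intermediate
14 | cis-1,5-dimethylbicyclo[3.3.0]octane-3,7-dione | O=C1C[C@]2(C)CC(=O)C[C@]2(C)C1 | starting material
15 | monoketal of 14 with 2,2-dimethylpropane-1,3-diol (meso) | O=C1C[C@]2(C)CC3(OCC(C)(C)CO3)C[C@]2(C)C1 | intermediate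
16 | hydrazone of 15 | NN=C1C[C@]2(C)CC3(OCC(C)(C)CO3)C[C@]2(C)C1 | intermediate
17 | cis-1,5-dimethylbicyclo[3.3.0]octan-3-one 2,2-dimethylpropane-1,3-diyl ketal | O1CC(C)(C)COC12C[C@]3(C)CCC[C@]3(C)C2 | intermediate
18 | cis-1,5-dimethylbicyclo[3.3.0]octan-3-one (meso) | O=C1C[C@]2(C)CCC[C@]2(C)C1 | intermediate
19 | lithium (1R,5S)-1,5-dimethylbicyclo[3.3.0]oct-2-en-3-olate | [Li]OC1=C[C@@]2(C)CCC[C@@]2(C)C1 | intermediate
20 | (1R,5S)-1,5-dimethyl-3-(trimethylsilyloxy)bicyclo[3.3.0]oct-2-ene | C[Si](C)(C)OC1=C[C@@]2(C)CCC[C@@]2(C)C1 | intermediate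
21 | 2-[(1S,2S)-2-formyl-1,2-dimethylcyclopentyl]acetic acid | OC(=O)C[C@]1(C)CCC[C@]1(C)C=O | intermediate
22 | 2-methylbut-3-yn-2-ol | CC(C)(O)C#C | starting material
23 | tert-butyl(dimethyl)[(2-methylbut-3-yn-2-yl)oxy]silane | C#CC(C)(C)O[Si](C)(C)C(C)(C)C | intermediate
24 | lithium acetylide of 23 | [Li]C#CC(C)(C)O[Si](C)(C)C(C)(C)C | intermediate
25 | dilithium alkoxide carboxylate from 21 and 24 (carbinol epimers) | [Li]OC(=O)C[C@]1(C)CCC[C@]1(C)C(O[Li])C#CC(C)(C)O[Si](C)(C)C(C)(C)C | intermediate
26 | tert-butyldimethylsilyl ester of 27 | CC(C)(C)[Si](C)(C)OC(=O)C[C@]1(C)CCC[C@]1(C)C(O[Si](C)(C)C(C)(C)C)C#CC(C)(C)O[Si](C)(C)C(C)(C)C | intermediate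
27 | 2-[(1S,2S)-2-[1,4-bis(tert-butyldimethylsilyloxy)-4-methylpent-2-yn-1-yl]-1,2-dimethylcyclopentyl]acetic acid (carbinol epimers) | OC(=O)C[C@]1(C)CCC[C@]1(C)C(O[Si](C)(C)C(C)(C)C)C#CC(C)(C)O[Si](C)(C)C(C)(C)C | intermediate
28 | 2-thioxopyridin-1(2H)-yl ester of 27 | S=c1ccccn1OC(=O)C[C@]2(C)CCC[C@]2(C)C(O[Si](C)(C)C(C)(C)C)C#CC(C)(C)O[Si](C)(C)C(C)(C)C | intermediate
29 | (1S,2R)-1-[1,4-bis(tert-butyldimethylsilyloxy)-4-methylpent-2-yn-1-yl]-2-(iodomethyl)-1,2-dimethylcyclopentane (carbinol epimers) | IC[C@]1(C)CCC[C@]1(C)C(O[Si](C)(C)C(C)(C)C)C#CC(C)(C)O[Si](C)(C)C(C)(C)C | intermediate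
30 | alkyllithium from 29 (Li in place of I, configuration unchanged) | [Li]C[C@]1(C)CCC[C@]1(C)C(O[Si](C)(C)C(C)(C)C)C#CC(C)(C)O[Si](C)(C)C(C)(C)C | intermediate
31 | 1-[(1S,2S)-2-{2-hydroxy-3-[(2R)-6-methoxy-2,8-dimethyl-2H-chromen-2-yl]propyl}-1,2-dimethylcyclopentyl]-1,4-bis(tert-butyldimethylsilyloxy)-4-methylpent-2-yne (carbinol epimers) | COc1cc(C)c2c(c1)C=C[C@@](C)(CC(O)C[C@]1(C)CCC[C@]1(C)C(O[Si](C)(C)C(C)(C)C)C#CC(C)(C)O[Si](C)(C)C(C)(C)C)O2 | intermediate
32 | 1-[(1S,2S)-2-{2-hydroxy-3-[(2R)-6-methoxy-2,8-dimethyl-2H-chromen-2-yl]propyl}-1,2-dimethylcyclopentyl]-4-methylpent-2-yne-1,4-diol (carbinol epimers) | COc1cc(C)c2c(c1)C=C[C@@](C)(CC(O)C[C@]1(C)CCC[C@]1(C)C(O)C#CC(C)(C)O)O2 | intermediate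
33 | 4-hydroxy-1-[(1S,2S)-2-{3-[(2R)-6-methoxy-2,8-dimethyl-2H-chromen-2-yl]-2-oxopropyl}-1,2-dimethylcyclopentyl]-4-methylpent-2-yn-1-one | COc1cc(C)c2c(c1)C=C[C@@](C)(CC(=O)C[C@]1(C)CCC[C@]1(C)C(=O)C#CC(C)(C)O)O2 | intermediate
34 | (Z)-4-hydroxy-1-[(1S,2S)-2-{3-[(2R)-6-methoxy-2,8-dimethyl-2H-chromen-2-yl]-2-oxopropyl}-1,2-dimethylcyclopentyl]-4-methylpent-2-en-1-one (CNP0137762.2) | COc1cc(C)c2c(c1)C=C[C@@](C)(CC(=O)C[C@]1(C)CCC[C@]1(C)C(=O)/C=C\C(C)(C)O)O2 | target

**Step count**

Total: 20 steps. Longest linear sequence: 13 steps (steps 1–9, then 17–20). Fragment 2 contributes 10 steps along its own line (10–13, 15–20).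

**Steps most likely to fail**

Step 6. The catalytic cycle may end too early by protodepalladation. It may also stall at a slow C–O reductive elimination, so that norbornene-retaining pathways take over. In addition, the bromo alcohol may be consumed by base-induced self-cyclisation.

The fallback sets out from 8 and returns at 10, forming the two bonds one after the other by known reactions. 4-Methoxy-2-methylaniline F1 is iodinated ortho to nitrogen (N-iodosuccinimide, MeCN) to 2-iodo-4-methoxy-6-methylaniline F2. Sandmeyer bromination (t-BuONO, CuBr2, MeCN) then gives 2-bromo-1-iodo-5-methoxy-3-methylbenzene F3.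

Nickel-catalysed reductive cross-electrophile coupling joins the C–I bond of F3 to the primary bromide 8 (NiI2, 4,4′-di-tert-butyl-2,2′-bipyridine, Zn, DMA, 60 °C). This coupling tolerates a free hydroxyl and gives (3S)-1-(2-bromo-5-methoxy-3-methylphenyl)-5-(tert-butyldiphenylsilyloxy)-3-methylpentan-3-ol F4. The established palladium-catalysed intramolecular etherification of aryl bromides with tertiary alcohols (Pd(OAc)2, 2-(di-tert-butylphosphino)-1,1′-binaphthyl, Cs2CO3, toluene, 100 °C) then closes O1–C8a to 10.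

Step 17. The basic alkyllithium may enolise the aldehyde, which would trigger beta-elimination of the aryloxide and ring opening. Alternatively, the carbanion may attack the alkyne intramolecularly if the mixture warms.

The fallback sets out from 13 and 29 and returns at 33, replacing carbonyl addition by a non-basic acyl cross-coupling at the ketone oxidation level. Pinnick oxidation of 13 (NaClO2, NaH2PO4, 2-methylbut-2-ene, t-BuOH/H2O) gives [(2R)-6-methoxy-2,8-dimethyl-2H-chromen-2-yl]acetic acid F5. This is converted (EtSH, DCC, DMAP) into the S-ethyl thioester F6.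

Zinc insertion into 29 (activated Zn, LiCl, THF, 40 °C) gives the alkylzinc iodide F7. Fukuyama coupling of F7 with F6 (PdCl2(PPh3)2, toluene, rt) gives the bis-silylated ketone F8. HF·pyridine in THF releases the keto diol F9 without base, and Dess–Martin oxidation of its single secondary carbinol gives 33.

Step 20. The electron-poor alkyne or the enone formed from it may be over-reduced. The Z-enone may isomerise on the catalyst, or C3=C4 may be saturated at the same time.

The fallback sets out from 32 and returns at 34, reversing the order of reduction and oxidation. The electron-rich propargylic diol unit of 32 is semihydrogenated first (H2, Pd/CaCO3 poisoned with Pb(OAc)2, quinoline, EtOAc) to the (Z)-ene-triol F10, a substrate class on which this reduction stops cleanly. Dess–Martin oxidation of its two secondary carbinols then gives 34 directly.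

**Further compounds**

F1 | step 6 | 4-methoxy-2-methylaniline (purchased) | COc1ccc(N)c(C)c1
F2 | step 6 | 2-iodo-4-methoxy-6-methylaniline | COc1cc(C)c(N)c(I)c1
F3 | step 6 | 2-bromo-1-iodo-5-methoxy-3-methylbenzene | COc1cc(C)c(Br)c(I)c1
F4 | step 6 | (3S)-1-(2-bromo-5-methoxy-3-methylphenyl)-5-(tert-butyldiphenylsilyloxy)-3-methylpentan-3-ol | COc1cc(C)c(Br)c(c1)CC[C@@](C)(CCO[Si](c2ccccc2)(c2ccccc2)C(C)(C)C)O
F5 | step 17 | [(2R)-6-methoxy-2,8-dimethyl-2H-chromen-2-yl]acetic acid | COc1cc(C)c2c(c1)C=C[C@@](C)(CC(=O)O)O2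
F6 | step 17 | S-ethyl [(2R)-6-methoxy-2,8-dimethyl-2H-chromen-2-yl]ethanethioate | COc1cc(C)c2c(c1)C=C[C@@](C)(CC(=O)SCC)O2
F7 | step 17 | alkylzinc iodide from 29 | I[Zn]C[C@]1(C)CCC[C@]1(C)C(O[Si](C)(C)C(C)(C)C)C#CC(C)(C)O[Si](C)(C)C(C)(C)C
F8 | step 17 | bis(tert-butyldimethylsilyl) ether of keto diol F9 | COc1cc(C)c2c(c1)C=C[C@@](C)(CC(=O)C[C@]1(C)CCC[C@]1(C)C(O[Si](C)(C)C(C)(C)C)C#CC(C)(C)O[Si](C)(C)C(C)(C)C)O2
F9 | step 17 | 1-[(1S,2S)-2-(1,4-dihydroxy-4-methylpent-2-yn-1-yl)-1,2-dimethylcyclopentyl]-3-[(2R)-6-methoxy-2,8-dimethyl-2H-chromen-2-yl]propan-2-one | COc1cc(C)c2c(c1)C=C[C@@](C)(CC(=O)C[C@]1(C)CCC[C@]1(C)C(O)C#CC(C)(C)O)O2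
F10 | step 20 | (Z)-1-[(1S,2S)-2-{2-hydroxy-3-[(2R)-6-methoxy-2,8-dimethyl-2H-chromen-2-yl]propyl}-1,2-dimethylcyclopentyl]-4-methylpent-2-ene-1,4-diol | COc1cc(C)c2c(c1)C=C[C@@](C)(CC(O)C[C@]1(C)CCC[C@]1(C)C(O)/C=C\C(C)(C)O)O2
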